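**Strategy.** The plan rests on cutting the C8–C9 bond shared by rings B and C (gibberellane numbering), together with C13–C14 and C13–C16. C9 is β to the C12 ketone and C8 is the quaternary junction of rings B, C and D. C9 is therefore offered as an enone carbon and C8 as an enol acetate carbon (latent C14 aldehyde), both attached to a ring A lactone. Intramolecular enone–alkene [2+2] photocycloaddition closes ring B through C8–C9 and forces C11 and C14 cis in a cyclobutane. Base then opens the strained ring by retro-aldol cleavage and recloses it as ring C. Ring D follows by gold-catalysed enol ether–alkyne cyclisation.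

Key step: step 12

Remark: locants C1–C19 follow gibberellane numbering of the target; α/β as in the usual gibberellin drawing (lactone bridge α).
Assumption: in step 4 the 1-phenylethylamine is used as the enantiomer whose salt with the (R)-acid is the less soluble one.

Step 1
Reactants: 1 pent-4-yn-1-ol
Product: 2 pent-4-ynal
Conditions: TEMPO (10 mol %), PhI(OAc)2 (1.1 equiv), CH2Cl2, rt
Reagents that add atoms: none
Why: Oxoammonium (TEMPO) oxidation should stop at the aldehyde and leave the terminal alkyne untouched.

Step 2
Reactants: 2 pent-4-ynal; 3 ethyl glyoxylate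
Product: 4 ethyl (2E)-3-formylhex-2-en-5-ynoate
Conditions: pyrrolidine (20 mol %), PhCO2H (20 mol %), 3 (1.5 equiv, PhMe solution), PhMe, 60 °C
Reagents that add atoms: none
Why: Amine-catalysed crossed aldol condensation: the enamine of 2 should add to the non-enolisable, highly electrophilic glyoxylate and dehydrate to the conjugated 3-formylacrylate, whose alkene geometry is of no later consequence.

Step 3
Reactants: 5 3-(hydroxymethyl)benzoic acid
Product: 6 rac-3-(hydroxymethyl)-1-methylcyclohexa-2,5-diene-1-carboxylic acid
Conditions: Li (5 equiv), NH3(l)/THF, −78 °C; MeI (1.5 equiv), −78 °C; NH4Cl, then aq. HCl to pH 3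
Reagents that add atoms: iodomethane, CI
Why: Birch reductive alkylation: the benzoate is reduced to the 1,4-dihydro dianion, which should be C-methylated at the carboxyl-bearing carbon, while the benzylic C–O bond is protected as its alkoxide.

Step 4
Reactants: 6 rac-3-(hydroxymethyl)-1-methylcyclohexa-2,5-diene-1-carboxylic acid
Product: 8 (R)-3-(hydroxymethyl)-1-methylcyclohexa-2,5-diene-1-carboxylic acid, via phenylethylammonium salt 7 (not isolated)
Conditions: 1-phenylethylamine (1.0 equiv, the enantiomer that crystallises with the (R)-acid), EtOAc/EtOH, fractional crystallisation; moist salt partitioned between Et2O and 1 M HCl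
Reagents that add atoms: none
Why: Classical resolution through diastereomeric ammonium carboxylates should fix C4, the stereocentre from which all others are relayed.

Step 5
Reactants: 8 (R)-3-(hydroxymethyl)-1-methylcyclohexa-2,5-diene-1-carboxylic acid
Product: 9 ring A iodolactone (19,10-lactone with CH2OH on C10 and iodine on C5)
Conditions: I2 (1.1 equiv), NaHCO3 (3 equiv), MeCN/H2O, 0 °C, dark
Reagents that add atoms: iodine, II
Why: Iodolactonisation: the iodonium ion should form on the more nucleophilic trisubstituted C5=C10 alkene and be opened by the carboxylate at tertiary C10 from its own face (Markovnikov, anti addition), so O10 is cis to C19 and the C5 iodide is trans to O10.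

Step 6
Reactants: 9 ring A iodolactone; 4 ethyl (2E)-3-formylhex-2-en-5-ynoate
Product: 10 Giese adduct (C5–C6 bond formed; mixture of epimers at C6 and C8)
Conditions: 4 (4 equiv), Bu3SnH (1.3 equiv, syringe pump), Et3B (20 mol %)/air, PhMe, −40 °C
Reagents that add atoms: none
Why: Giese reaction: the bridging C5 radical should add to the ester-bearing, less substituted alkene carbon (β to the aldehyde) from the face syn to the hydrogen-free lactone bridge and anti to the axial C1–H, placing C6 α, while low temperature and excess acceptor should outrun direct reduction and homoallyl rearrangement.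

Step 7
Reactants: 10 Giese adduct
Product: 11 2β,3β-diol (triol aldehyde)
Conditions: OsO4 (2 mol %), N-methylmorpholine N-oxide (1.5 equiv), acetone/H2O 5:1, rt
Reagents that add atoms: N-methylmorpholine N-oxide, C[N+]1([O-])CCOCC1; water, O
Why: Upjohn dihydroxylation: OsO4 should add suprafacially to the only electron-rich alkene from the β face, anti to the axial C4–C19 and C10–O bonds of the lactone bridge, giving the 2β,3β-diol.

Step 8
Reactants: 11 triol aldehyde
Product: 12 2,3-acetonide with the C9 hydroxyl as 2-methoxypropan-2-yl ether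
Conditions: 2-methoxypropene (5 equiv), pyridinium p-toluenesulfonate (5 mol %), CH2Cl2, 0 °C; Et3N quench
Reagents that add atoms: 2-methoxypropene, COC(C)=C
Why: Acid-catalysed ketalisation should convert the cis-diol into the isopropylidene acetal and add the neopentyl alcohol to the enol ether as an acid-labile mixed ketal in the same operation.

Step 9
Reactants: 12 protected aldehyde
Product: 13 enol acetate (C8=C14–OAc; E/Z mixture; C6 epimers)
Conditions: Ac2O (5 equiv), Et3N (6 equiv), DMAP (20 mol %), CH2Cl2, rt to 40 °C
Reagents that add atoms: acetic anhydride, CC(=O)OC(C)=O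
Why: DMAP-catalysed O-acetylation of the aldehyde enolate should give the enol acetate and erase the C8 stereocentre, with no Lewis acid and no enone present that could trigger a thermal C–C bond formation.

Step 10
Reactants: 13 enol acetate
Product: 14 C9 primary alcohol
Conditions: pyridinium p-toluenesulfonate (10 mol %), MeOH, 0 °C
Reagents that add atoms: none
Why: Mild acid methanolysis should cleave the acyclic mixed ketal far faster than the cyclic acetonide or the enol acetate.

Step 11
Reactants: 14 C9 primary alcohol
Product: 16 (E)-enone (C10–CH=CH–C(O)CH3 beside the C8=C14 enol acetate), via neopentyl aldehyde 15 (not isolated)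
Conditions: Dess–Martin periodinane (1.3 equiv), CH2Cl2, 0 °C to rt; then Ph3P=CHC(O)CH3 (4 equiv), 40 °C
Reagents that add atoms: 1-(triphenylphosphoranylidene)propan-2-one, CC(=O)C=P(c1ccccc1)(c1ccccc1)c1ccccc1
Why: Dess–Martin oxidation followed in the same flask by Wittig olefination with the stabilised ylide should give the (E)-enone, installed only now because an unsaturated group on C10 would have migrated to the C5 radical of step 6.

Step 12
Reactants: 16 (E)-enone enol acetate (mixture of C6 epimers and enol acetate E/Z isomers)
Product: 17 cyclobutane photoadduct (ring B closed by C8–C9; cyclobutane C8–C9–C11–C14)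
Conditions: hν (350 nm, Pyrex), degassed MeCN (5 mM), rt
Reagents that add atoms: none
Why: Excitation of the enone and intersystem crossing give a twisted triplet whose β-carbon C9 bonds to C8 of the enol acetate in a 5-exo closure that makes ring B (rule of five), and the resulting 1,4-biradical (C11 α-keto, C14 α-acetoxy) collapses to the four-membered ring after spin inversion. The closest known reaction type is the intramolecular enone–alkene [2+2] photocycloaddition of 1,6-dienes to bicyclo[3.2.0]heptanes with enol esters as partners (de Mayo type). C9 should be set by allylic strain at C10, the C9=C11 bond eclipsing the small axial C10–O bond and not C1, so that C11 ends α and H9 β; C8 is set by the cyclobutane, which can only be cis-fused to the five-membered ring, so C14 is α and the propargyl group β. Biradicals of the wrong relative configuration cannot close and revert, and E/Z isomerisation of enone or enol acetate only feeds the same biradical, so all isomers of 16 should converge on one C8/C9 configuration, while C6, C11 and C14 stay mixed and are corrected or erased in step 13. The step needs selective excitation and straight regiochemistry: 350 nm light addresses only the enone, and the three-atom tether C10–C5–C6 enforces C9–C8 bonding. A thermal Michael addition would be free to give the trans arrangement, which the congested cyclobutane excludes.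

Step 13
Reactants: 17 cyclobutane photoadduct
Product: 21 tricyclic enone (rings A, B, C; 12-oxo, C13=C14; 6β ester), via cyclobutanol 18 (not isolated), via keto aldehyde 19 (not isolated), via aldol adduct 20 (not isolated)
Conditions: NaOEt (0.5 equiv), EtOH, 0 °C to 50 °C; AcOH quench
Reagents that add atoms: none
Why: Ethoxide should remove the acetate, the cyclobutanol alkoxide should undergo strain-driven retro-aldol cleavage of C11–C14, and the methyl ketone should close ring C by aldol condensation onto the non-enolisable C14 aldehyde, while the C6 ester equilibrates to the β (convex-face) configuration.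

Step 14
Reactants: 21 tricyclic enone
Product: 22 silyl enol ether (C12(OSi)=C13)
Conditions: K[BH(s-Bu)3] (1.1 equiv), THF, −78 °C; then t-BuMe2SiOTf (1.3 equiv), −78 to 0 °C
Reagents that add atoms: tert-butyldimethylsilyl trifluoromethanesulfonate, CC(C)(C)[Si](C)(C)OS(=O)(=O)C(F)(F)F
Why: Conjugate reduction of the β-unsubstituted cyclohexenone by the hindered borohydride should give the C12/C13 enolate regiospecifically, which is trapped on oxygen.

Step 15
Reactants: 22 silyl enol ether
Product: 23 ethyl ester acetonide of the target (ring D closed)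
Conditions: [Au(NCMe){P(t-Bu)2(biphenyl-2-yl)}]SbF6 (5 mol %), CH2Cl2/MeOH 10:1, rt
Reagents that add atoms: none
Why: Cationic monovalent gold should activate the terminal alkyne for 5-exo-dig attack by C13 of the silyl enol ether (Conia-ene-type carbocyclisation), giving the C13–C16 bond and the exocyclic methylene after protodeauration, with C13 fixed by the bicyclo[3.2.1]octane bridge.

Step 16
Reactants: 23 ethyl ester acetonide
Product: 25 target, via acetonide acid 24 (not isolated)
Conditions: LiOH (10 equiv), THF/EtOH/H2O, 50 °C; then 2 M HCl to pH 1, THF, rt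
Reagents that add atoms: lithium hydroxide, [Li+].[OH-]
Why: Saponification is run while the diol is still masked, so no retro-aldol epimerisation at C3 can occur, and acidification should then re-close any opened lactone and hydrolyse the acetonide.

**Compound list**

1 | pent-4-yn-1-ol | C#CCCCO | starting material
2 | pent-4-ynal | C#CCCC=O | intermediate
3 | ethyl glyoxylate (ethyl 2-oxoacetate) | CCOC(=O)C=O | starting material
4 | ethyl (2E)-3-formylhex-2-en-5-ynoate | CCOC(=O)/C=C(/C=O)CC#C | intermediate
5 | 3-(hydroxymethyl)benzoic acid | OCc1cccc(c1)C(=O)O | starting material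
6 | rac-3-(hydroxymethyl)-1-methylcyclohexa-2,5-diene-1-carboxylic acid | OCC1=CC(C)(C(=O)O)C=CC1 | intermediate
7 | 1-phenylethylammonium (R)-3-(hydroxymethyl)-1-methylcyclohexa-2,5-diene-1-carboxylate (one diastereomer; configuration of the amine not encoded in the SMILES) | OCC1=C[C@](C)(C(=O)[O-])C=CC1.CC([NH3+])c1ccccc1 | intermediate
8 | (R)-3-(hydroxymethyl)-1-methylcyclohexa-2,5-diene-1-carboxylic acid (quaternary carbon = C4; CH2OH = C9 on C10) | OCC1=C[C@](C)(C(=O)O)C=CC1 | intermediate
9 | ring A iodolactone, 5-(hydroxymethyl)-8-iodo-1-methyl-6-oxabicyclo[3.2.1]oct-2-en-7-one: 19,10-lactone with O10 cis to C19, CH2OH on C10, iodine on C5 trans to the lactone oxygen, C2=C3 | OC[C@@]12CC=C[C@@](C)(C(=O)O1)[C@@H]2I | intermediate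
10 | Giese adduct, ethyl 3-formyl-2-[5-(hydroxymethyl)-1-methyl-7-oxo-6-oxabicyclo[3.2.1]oct-2-en-8-yl]hex-5-ynoate: side chain on C5 syn to the lactone bridge (H5 β); C6 bears CO2Et, C8 bears CHO (C14) and propargyl (C15–C17); epimers at C6 and C8 | OC[C@@]12CC=C[C@@](C)(C(=O)O1)[C@H]2C(C(=O)OCC)C(C=O)CC#C | intermediate
11 | 2β,3β-diol of 10 (triol aldehyde; epimers at C6 and C8) | OC[C@@]12C[C@H](O)[C@H](O)[C@@](C)(C(=O)O1)[C@H]2C(C(=O)OCC)C(C=O)CC#C | intermediate
12 | 2β,3β-O-isopropylidene acetal of 11 with the C9 oxygen as 2-methoxypropan-2-yl ether (epimers at C6 and C8) | COC(C)(C)OC[C@@]12C[C@@H]3OC(C)(C)O[C@@H]3[C@@](C)(C(=O)O1)[C@H]2C(C(=O)OCC)C(C=O)CC#C | intermediate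
13 | enol acetate of 12: C8=C14H–OAc, C8 bearing propargyl (E/Z mixture; C6 epimers) | COC(C)(C)OC[C@@]12C[C@@H]3OC(C)(C)O[C@@H]3[C@@](C)(C(=O)O1)[C@H]2C(C(=O)OCC)C(CC#C)=COC(C)=O | intermediate
14 | C9 primary alcohol (mixed ketal removed; acetonide and enol acetate kept) | OC[C@@]12C[C@@H]3OC(C)(C)O[C@@H]3[C@@](C)(C(=O)O1)[C@H]2C(C(=O)OCC)C(CC#C)=COC(C)=O | intermediate
15 | C9 aldehyde on quaternary C10 | O=C[C@@]12C[C@@H]3OC(C)(C)O[C@@H]3[C@@](C)(C(=O)O1)[C@H]2C(C(=O)OCC)C(CC#C)=COC(C)=O | intermediate
16 | photosubstrate: (E)-4-oxopent-2-en-2... i.e. C10–CH=CH–C(O)CH3 (C9=C11, C12 ketone, C13 methyl) and C8=C14 enol acetate on the acetonide-protected ring A lactone | CC(=O)/C=C/[C@@]12C[C@@H]3OC(C)(C)O[C@@H]3[C@@](C)(C(=O)O1)[C@H]2C(C(=O)OCC)C(CC#C)=COC(C)=O | intermediate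
17 | cyclobutane photoadduct: ring B (C5, C6, C8, C9, C10) trans-fused to ring A and cis-fused to cyclobutane C8–C9–C11–C14 on the α face; 8β-propargyl, H9 β, 14-acetoxy, 11-acetyl (C6, C11, C14 unassigned) | C#CC[C@]23C(OC(C)=O)C(C(C)=O)[C@H]2[C@@]12C[C@@H]4OC(C)(C)O[C@@H]4[C@@](C)(C(=O)O1)[C@H]2C3C(=O)OCC | intermediate
18 | cyclobutanol (14-hydroxy analogue of 17) | C#CC[C@]23C(O)C(C(C)=O)[C@H]2[C@@]12C[C@@H]4OC(C)(C)O[C@@H]4[C@@](C)(C(=O)O1)[C@H]2C3C(=O)OCC | intermediate
19 | cis keto aldehyde: ring B with 8α-formyl (C14), 8β-propargyl and 9α-(2-oxopropyl) (C11–C13) | C#CC[C@]3(C=O)[C@@H](CC(C)=O)[C@@]12C[C@@H]4OC(C)(C)O[C@@H]4[C@@](C)(C(=O)O1)[C@H]2C3C(=O)OCC | intermediate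
20 | aldol adduct: ring C closed, 14-hydroxy-12-ketone | C#CC[C@]34C(O)CC(=O)C[C@H]3[C@@]12C[C@@H]5OC(C)(C)O[C@@H]5[C@@](C)(C(=O)O1)[C@H]2C4C(=O)OCC | intermediate
21 | tricyclic enone: rings A, B, C; 12-oxo, C13=C14; 8β-propargyl; 6β-CO2Et; 19,10-lactone; 2β,3β-acetonide | C#CC[C@]34C=CC(=O)C[C@H]3[C@@]12C[C@@H]5OC(C)(C)O[C@@H]5[C@@](C)(C(=O)O1)[C@H]2[C@@H]4C(=O)OCC | intermediate
22 | tert-butyldimethylsilyl enol ether of the 13,14-dihydro ketone: C12(OSi)=C13, C14H2 | C#CC[C@]34CC=C(O[Si](C)(C)C(C)(C)C)C[C@H]3[C@@]12C[C@@H]5OC(C)(C)O[C@@H]5[C@@](C)(C(=O)O1)[C@H]2[C@@H]4C(=O)OCC | intermediate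
23 | ethyl ester 2,3-acetonide of the target (tetracyclic, 12-oxo, 16-methylene) | C=C1C[C@]23C[C@H]1C(=O)C[C@H]2[C@@]12C[C@@H]4OC(C)(C)O[C@@H]4[C@@](C)(C(=O)O1)[C@H]2[C@@H]3C(=O)OCC | intermediate
24 | 2,3-acetonide of the target acid | C=C1C[C@]23C[C@H]1C(=O)C[C@H]2[C@@]12C[C@@H]4OC(C)(C)O[C@@H]4[C@@](C)(C(=O)O1)[C@H]2[C@@H]3C(=O)O | intermediate
25 | CNP0307952.1, 2β,3β-dihydroxy-12-oxo-20-norgibberell-16-ene-7,19-dioic acid 19,10-lactone | C=C1C[C@]23C[C@H]1C(=O)C[C@H]2[C@@]12C[C@H](O)[C@H](O)[C@@](C)(C(=O)O1)[C@H]2[C@@H]3C(=O)O | target

**Count and risks**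

Total steps: 16 (steps 1–2 make fragment 4; steps 3–16 are the main line). Longest linear sequence: 14 steps (5 to 25).

Steps most likely to fail:

1. Step 12. The acyclic enone may lose most of its excitation by E/Z twisting, and discrimination between the two faces of C9 may be insufficient. The fallback is a thermal anionic Michael–aldol annulation that sets out from 16 and returns at 21. NaOEt in EtOH (0 °C, then 50 °C) removes the enol acetate and gives the enolate of the aldehyde enone F1. Its C8 should add 5-exo to C9 of the enone (reversible Michael addition) to give keto aldehyde 19, which condenses to 21 as in step 13. The cis relationship is then not enforced by a ring; it rests on the cis adduct being the one that closes ring C readily and drains the Michael equilibrium.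

2. Step 6. The hindered bridging radical may be reduced before it adds, may rearrange by 1,2-vinyl shift through C3, or may be attacked on the wrong face of C5. The fallback is a polarity-reversed radical carbolactonisation that sets out from 8 and 4 and returns at 10. Compound 4 with iodotrimethylsilane (CH2Cl2, −40 °C) and then methanol should add iodide β to the aldehyde and acetalise it, giving ethyl 3-(dimethoxymethyl)-2-iodohex-5-ynoate F2. Et3B/air in aqueous EtOH with NaHCO3 then starts an iodine-atom-transfer addition of F2 to acid 8. The electrophilic α-ester radical attacks C5 of the electron-rich C5=C10 alkene, and the tertiary C10 iodide is displaced by the C19 carboxylate to give the lactone acetal F3. Pyridinium p-toluenesulfonate in wet acetone hydrolyses the acetal to 10. No bridging radical and no tin hydride are involved; the C5 face is governed by C4 and by the lactone closure.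

3. Step 15. The silyl enol ether may be protodesilylated before the C–C bond forms, returning the ketone. The fallback is a radical ring D closure that sets out from 22 and returns at 23. N-Iodosuccinimide (THF, −78 °C) converts 22 into the 13-iodo-12-ketone F4. Bu3SnH with Et3B/air (PhH, rt) generates the C13 α-keto radical, which should cyclise 5-exo-dig onto the alkyne, and the vinyl radical takes hydrogen to give 23.

**Further compounds**

F1 | step 12 | aldehyde enone (deacetylated 16; epimers at C6 and C8) | CC(=O)/C=C/[C@@]12C[C@@H]3OC(C)(C)O[C@@H]3[C@@](C)(C(=O)O1)[C@H]2C(C(=O)OCC)C(C=O)CC#C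
F2 | step 6 | ethyl 3-(dimethoxymethyl)-2-iodohex-5-ynoate | CCOC(=O)C(I)C(CC#C)C(OC)OC
F3 | step 6 | dimethyl acetal of 10 (lactone acetal) | OC[C@@]12CC=C[C@@](C)(C(=O)O1)[C@H]2C(C(=O)OCC)C(CC#C)C(OC)OC
F4 | step 15 | 13-iodo-12-ketone (13,14-dihydro-21 iodinated at C13) | C#CC[C@]34CC(I)C(=O)C[C@H]3[C@@]12C[C@@H]5OC(C)(C)O[C@@H]5[C@@](C)(C(=O)O1)[C@H]2[C@@H]4C(=O)OCC
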